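**Plan** (labdane numbering for all atoms, also in the open-chain precursors)

- **Cuts:** first O9–COPh and the two protecting groups. Then 9α-OH/Δ7 ⇒ 8α,9α-epoxy-7-ketone ⇒ 8-en-7-one ⇒ Δ8 alkene (Wharton logic), then C12–C13. The key cut is C9–C10 with re-joining of C2–C10, which turns ring A into a cyclopentanone fused to a cyclopropane. Last come C1–C2/C2–C10 (carbene) and C4–C5 ([3,3]).
- **Enabling feature:** in ring A the C3 oxygen is γ to the methyl-bearing A/B junction carbon C10 (path C3–C2–C1–C10) and is flanked by the C4 gem-dimethyl group. The C2–C10 bond of a 5-methylbicyclo[3.1.0]hexan-2-one is therefore a masked C3 enol plus tertiary C10 cation, and the C8=C9 alkene of the chain on C5 is placed to trap it.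
- **Forward order:** C11 bromo-diene chain → allylic isobutyrate → C4–C5 by [3,3] → diazoketone → five-membered ring plus cyclopropane → one acid-catalysed isomerisation that enlarges this ring to ring A and closes ring B → side chain at C12 → ring B oxidation and transposition → benzoate → deprotection.
- **Stereochemistry:** C5 comes from an enantioselective Ireland–Claisen rearrangement (recoverable chiral boron controller). C10 follows from C5 (chair closure, trans-decalin). C3 is set by axial hydride attack, C9 by α-face epoxidation anti to CH3-20 and a stereoretentive Wharton transposition, and Δ13 E by syn-carbocupration.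

Key step: step 8

The controller enantiomer is chosen to deliver the (3R)-acid of step 5. The sense of induction is not documented for an isobutyrate, but both enantiomers are equally available.

Step 1
Reactants: 1 6-methylhept-5-en-2-one; 2 cyclopropylmagnesium bromide
Product: 3 2-cyclopropyl-6-methylhept-5-en-2-ol (racemic)
Conditions: THF, 0 °C; aq NH4Cl
Reagents that add atoms: none
Why: Grignard 1,2-addition to a methyl ketone; the new carbinol centre is racemic and is destroyed in step 2.

Step 2
Reactants: 3 2-cyclopropyl-6-methylhept-5-en-2-ol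
Product: 4 (3E)-1-bromo-4,8-dimethylnona-3,7-diene (homogeranyl bromide)
Conditions: MgBr2·OEt2, Et2O, reflux
Reagents that add atoms: magnesium dibromide (as etherate), Br[Mg]Br
Why: Julia-type cyclopropylcarbinyl-to-homoallyl rearrangement, in which bromide opens the ionising carbinol through the arrangement that keeps the larger chain away from the ring and so favours the E alkene; any Z isomer is harmless because C9 is flattened again in step 8.

Step 3
Reactants: 4 (3E)-1-bromo-4,8-dimethylnona-3,7-diene
Product: 5 (2E,6E)-9-bromo-2,6-dimethylnona-2,6-dien-1-ol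
Conditions: SeO2 (cat.), t-BuOOH, CH2Cl2, 0 → 23 °C
Reagents that add atoms: tert-butyl hydroperoxide, CC(C)(C)OO (oxygen relayed by catalytic SeO2, O=[Se]=O)
Why: Riley-type allylic hydroxylation (ene reaction, then [2,3]-shift) should pick the E-methyl group of the terminal, least hindered trisubstituted alkene, as in other open-chain polyprenyl systems.

Step 4
Reactants: 5 (2E,6E)-9-bromo-2,6-dimethylnona-2,6-dien-1-ol; 6 2-methylpropanoyl chloride
Product: 7 (2E,6E)-9-bromo-2,6-dimethylnona-2,6-dien-1-yl 2-methylpropanoate
Conditions: Et3N, DMAP (cat.), CH2Cl2, 0 °C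
Reagents that add atoms: none
Why: Routine O-acylation of a primary allylic alcohol; it brings in C3, C4 and both C4 methyl groups.

Step 5
Reactants: 7 (2E,6E)-9-bromo-2,6-dimethylnona-2,6-dien-1-yl 2-methylpropanoate
Product: 9 (3R)-3-[(3E)-6-bromo-3-methylhex-3-en-1-yl]-2,2,4-trimethylpent-4-enoic acid, via boron ketene acetal 8 (not isolated)
Conditions: threo-1,2-diphenylethane-1,2-diamine bis[3,5-bis(trifluoromethyl)benzenesulfonamide] (whichever enantiomer delivers the (3R)-acid), BBr3, CH2Cl2, 23 °C, then vacuum; 7, i-Pr2NEt, CH2Cl2, −78 → −20 °C; aqueous work-up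
Reagents that add atoms: trans-2-bromo-1,3,2-diazaborolidine made in the flask (its boron unit sits in 8 only), BrB1N(S(=O)(=O)c2cc(C(F)(F)F)cc(C(F)(F)F)c2)C(c2ccccc2)C(c2ccccc2)N1S(=O)(=O)c1cc(C(F)(F)F)cc(C(F)(F)F)c1
Why: Enantioselective Ireland–Claisen rearrangement: soft enolisation gives a boron ketene acetal without any E/Z question (both α-groups are methyl), the chair [3,3]-shift joins C4 to C5 and moves the alkene to C10=C1, and the chiral controller selects the face of the E alkene and so sets C5.

Step 6
Reactants: 9 (3R)-3-[(3E)-6-bromo-3-methylhex-3-en-1-yl]-2,2,4-trimethylpent-4-enoic acid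
Product: 11 (4R)-4-[(3E)-6-bromo-3-methylhex-3-en-1-yl]-1-diazo-3,3,5-trimethylhex-5-en-2-one, via acid chloride 10 (not isolated)
Conditions: (COCl)2, DMF (cat.), CH2Cl2, 0 → 23 °C; CH2N2 (excess), Et2O, 0 °C
Reagents that add atoms: diazomethane, C=[N+]=[N-]; oxalyl chloride, O=C(Cl)C(=O)Cl (chlorine of 10 only)
Why: Acylation of diazomethane by an acid chloride (first half of the Arndt–Eistert sequence) works also for pivaloyl-type chlorides; it adds C2, and the C5 centre is not enolisable.

Step 7
Reactants: 11 (4R)-4-[(3E)-6-bromo-3-methylhex-3-en-1-yl]-1-diazo-3,3,5-trimethylhex-5-en-2-one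
Product: 12 (1R,4R,5R)-4-[(3E)-6-bromo-3-methylhex-3-en-1-yl]-3,3,5-trimethylbicyclo[3.1.0]hexan-2-one (chain anti to the cyclopropane methylene)
Conditions: Rh2(OAc)4 (1 mol %), CH2Cl2, slow addition, 23 °C
Reagents that add atoms: none
Why: Intramolecular carbenoid cyclopropanation of a γ,δ-unsaturated diazoketone: the three-atom tether reaches only the near 1,1-disubstituted alkene and allows only the cis-fused bicycle, so C2 and C10 are set together; addition that leaves the chain anti to the new methylene gives 12, and the epimeric pair would feed the same C10 cation in step 8.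

Step 8
Reactants: 12 (1R,4R,5R)-4-[(3E)-6-bromo-3-methylhex-3-en-1-yl]-3,3,5-trimethylbicyclo[3.1.0]hexan-2-one
Product: 15 12-bromo-13,14,15,16-tetranorlabd-8-en-3-one (5α-H/10β-CH3 trans-decalin), via ring-expanded enol cation 13 (not isolated), via labd-7-ene isomer 14 (not isolated)
Conditions: TfOH (20 mol %), CH2Cl2, −78 → −20 °C, then 0 °C; Et3N quench
Reagents that add atoms: none
Why: Proposed new method: Protonation of the C3 carbonyl weakens the ring-fusion bond C2–C10, the only cyclopropane bond whose heterolysis leaves a tertiary cation; as it breaks, the cyclopentanone ring C2–C3–C4–C5–C10 takes the methylene C1 into its perimeter and becomes six-membered ring A (enol cation 13), C9 of the C8=C9 alkene adds to C10, the C8 cation loses a proton (first mainly to 14), and the same acid then moves the alkene to the tetrasubstituted C8=C9 position of 15 while the enol returns to the C3 ketone. The closest known reaction types are the acid-induced thujane-to-p-menthane ring enlargement (sabinene to terpinen-4-ol, sabina ketone to 4-isopropylcyclohexenone) and the acid-promoted opening of cyclopropyl ketones with participation of a tethered alkene; joining the two in one ring-enlarging bicyclisation is the new element. Ring A is not closed but enlarged from five to six atoms by cleavage of a shared bond, and ring B closes in the 6-endo-trig mode of a cation–olefin cyclisation. The one lasting new stereocentre, C10, is controlled by C5: in the chair-like closure the C5 chain is equatorial and C9 bonds to C10 anti to the departing C2, so the C9–C10 bond ends equatorial and CH3-20 axial and anti to H-5 (trans-decalin), while C5 itself is not touched and C9 is flattened again. The step needs internal instead of external cyclopropane cleavage (secured by the methyl group on C10 and by the absence of an external nucleophile, triflate being inert), capture of the cation faster than loss of H-5, which would erase the only stereocentre (secured by the short tether, the nucleophilic trisubstituted alkene and the low starting temperature), and a stop after two rings (secured by ending the chain in CH2Br, which is no π-nucleophile).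

Step 9
Reactants: 15 12-bromo-13,14,15,16-tetranorlabd-8-en-3-one
Product: 16 12-bromo-13,14,15,16-tetranorlabd-8-en-3β-ol
Conditions: NaBH4, MeOH–CH2Cl2, 0 °C
Reagents that add atoms: none
Why: Borohydride reduction of a 4,4-dimethyl-3-ketone: axial attack from the α-face, away from the axial 4β- and 10β-methyl groups, gives the equatorial 3β-alcohol and sets C3.

Step 10
Reactants: 16 12-bromo-13,14,15,16-tetranorlabd-8-en-3β-ol
Product: 17 12-bromo-3β-(triethylsilyloxy)-13,14,15,16-tetranorlabd-8-ene
Conditions: TESOTf, 2,6-lutidine, CH2Cl2, 0 °C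
Reagents that add atoms: triethylsilyl triflate, CC[Si](CC)(CC)OS(=O)(=O)C(F)(F)F
Why: Silyl triflate silylation handles the neopentyl-type secondary alcohol; the ether masks O3 for the organometallic, oxidative and basic steps that follow.

Step 11
Reactants: 17 12-bromo-3β-(triethylsilyloxy)-13,14,15,16-tetranorlabd-8-ene; 18 methyl but-2-ynoate
Product: 21 methyl 3β-(triethylsilyloxy)labda-8,13E-dien-15-oate, via Grignard reagent 19 (not isolated), via alkylcopper 20 (not isolated)
Conditions: Mg, THF, 40 °C; CuBr·SMe2, −40 °C; 18, −78 °C; aq NH4Cl, −78 °C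
Reagents that add atoms: magnesium, [Mg] (in 19 only); CuBr·SMe2, Br[Cu].CSC (copper of 20 only)
Why: Carbocupration (conjugate addition of an alkylcopper to an acetylenic ester): syn addition across the triple bond and protonation with retention at −78 °C put C12 trans to the ester, which is the E geometry of the target.

Step 12
Reactants: 21 methyl 3β-(triethylsilyloxy)labda-8,13E-dien-15-oate
Product: 22 methyl 7-oxo-3β-(triethylsilyloxy)labda-8,13E-dien-15-oate
Conditions: CrO3, 3,5-dimethylpyrazole, CH2Cl2, −20 °C
Reagents that add atoms: chromium trioxide, O=[Cr](=O)=O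
Why: Allylic oxidation with the CrO3–dimethylpyrazole complex: of the allylic sites of the only electron-rich alkene the ring methylene C7 is the most accessible and gives the conjugated ketone, while the enoate alkene is deactivated.

Step 13
Reactants: 22 methyl 7-oxo-3β-(triethylsilyloxy)labda-8,13E-dien-15-oate
Product: 23 methyl 8α,9α-epoxy-7-oxo-3β-(triethylsilyloxy)labd-13E-en-15-oate
Conditions: t-BuOOH, BnMe3NOH (cat.), THF, 0 → 23 °C
Reagents that add atoms: tert-butyl hydroperoxide, CC(C)(C)OO
Why: Weitz–Scheffer nucleophilic epoxidation, known for α-methyl enones whose β-carbon adjoins an angular methyl carbon: the peroxide adds to C9 axially from the α-face anti to CH3-20 and so sets C8 and C9, and the β,β-disubstituted ester does not compete.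

Step 14
Reactants: 23 methyl 8α,9α-epoxy-7-oxo-3β-(triethylsilyloxy)labd-13E-en-15-oate
Product: 24 methyl 9α-hydroxy-3β-(triethylsilyloxy)labda-7,13E-dien-15-oate
Conditions: N2H4·H2O, AcOH, MeOH, 0 → 23 °C
Reagents that add atoms: none
Why: Wharton transposition: hydrazone formation at C7, epoxide opening and loss of N2 place the alkene at C7=C8 without ambiguity and leave the oxygen on C9 with its α-configuration untouched.

Step 15
Reactants: 24 methyl 9α-hydroxy-3β-(triethylsilyloxy)labda-7,13E-dien-15-oate; 25 benzoyl chloride
Product: 27 methyl 9α-benzoyloxy-3β-(triethylsilyloxy)labda-7,13E-dien-15-oate, via potassium alkoxide 26 (not isolated)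
Conditions: KN(SiMe3)2, THF, −78 °C; 25, −78 → 0 °C
Reagents that add atoms: KN(SiMe3)2, C[Si](C)(C)[N-][Si](C)(C)C.[K+] (potassium of 26 only)
Why: Acylation of a preformed alkoxide is the usual answer to a tertiary alcohol that resists amine-catalysed acylation; O–H deprotonation outruns γ-deprotonation of the enoate at −78 °C, and no stereocentre is touched.

Step 16
Reactants: 27 methyl 9α-benzoyloxy-3β-(triethylsilyloxy)labda-7,13E-dien-15-oate
Product: 28 9α-benzoyloxy-3β-(triethylsilyloxy)labda-7,13E-dien-15-oic acid
Conditions: Me3SnOH, ClCH2CH2Cl, 80 °C; dilute HCl wash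
Reagents that add atoms: trimethyltin hydroxide, C[Sn](C)(C)O
Why: Neutral Me3SnOH cleavage is selective for the open methyl ester over the tertiary benzoate, which is shielded by C10 and C8.

Step 17
Reactants: 28 9α-benzoyloxy-3β-(triethylsilyloxy)labda-7,13E-dien-15-oic acid
Product: 29 9α-benzoyloxy-3β-hydroxylabda-7,13E-dien-15-oic acid (target)
Conditions: HF·pyridine, pyridine, THF, 0 °C
Reagents that add atoms: none
Why: Buffered fluoride desilylation removes the triethylsilyl group quickly enough to spare the acid-sensitive tertiary allylic benzoate.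

**Compound list**

1 | 6-methylhept-5-en-2-one | CC(=O)CCC=C(C)C | starting material
2 | cyclopropylmagnesium bromide | Br[Mg]C1CC1 | starting material
3 | 2-cyclopropyl-6-methylhept-5-en-2-ol (racemic) | CC(O)(CCC=C(C)C)C1CC1 | intermediate
4 | (3E)-1-bromo-4,8-dimethylnona-3,7-diene | CC(C)=CCC/C(C)=C/CCBr | intermediate
5 | (2E,6E)-9-bromo-2,6-dimethylnona-2,6-dien-1-ol | OC/C(C)=C/CC/C(C)=C/CCBr | intermediate
6 | 2-methylpropanoyl chloride | CC(C)C(=O)Cl | starting material
7 | (2E,6E)-9-bromo-2,6-dimethylnona-2,6-dien-1-yl 2-methylpropanoate | CC(C)C(=O)OC/C(C)=C/CC/C(C)=C/CCBr | intermediate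
8 | boron ketene acetal of 7 carrying the trans-diazaborolidine (controller drawn without its configuration, here and in step 5) | CC(C)=C(OC/C(C)=C/CC/C(C)=C/CCBr)OB1N(S(=O)(=O)c2cc(C(F)(F)F)cc(C(F)(F)F)c2)C(c2ccccc2)C(c2ccccc2)N1S(=O)(=O)c1cc(C(F)(F)F)cc(C(F)(F)F)c1 | intermediate
9 | (3R)-3-[(3E)-6-bromo-3-methylhex-3-en-1-yl]-2,2,4-trimethylpent-4-enoic acid | OC(=O)C(C)(C)[C@H](CC/C(C)=C/CCBr)C(C)=C | intermediate
10 | (3R)-3-[(3E)-6-bromo-3-methylhex-3-en-1-yl]-2,2,4-trimethylpent-4-enoyl chloride | ClC(=O)C(C)(C)[C@H](CC/C(C)=C/CCBr)C(C)=C | intermediate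
11 | (4R)-4-[(3E)-6-bromo-3-methylhex-3-en-1-yl]-1-diazo-3,3,5-trimethylhex-5-en-2-one | [N-]=[N+]=CC(=O)C(C)(C)[C@H](CC/C(C)=C/CCBr)C(C)=C | intermediate
12 | (1R,4R,5R)-4-[(3E)-6-bromo-3-methylhex-3-en-1-yl]-3,3,5-trimethylbicyclo[3.1.0]hexan-2-one | O=C1[C@@H]2C[C@]2(C)[C@@H](CC/C(C)=C/CCBr)C1(C)C | intermediate
13 | ring-expanded enol cation (ring A six-membered; C3 enol; C10 tertiary cation) | OC1=CC[C+](C)[C@@H](CC/C(C)=C/CCBr)C1(C)C | intermediate
14 | 12-bromo-13,14,15,16-tetranorlabd-7-en-3-one (5α-H, 9α-H, 10β-CH3) | CC1=CC[C@H]2C(C)(C)C(=O)CC[C@]2(C)[C@H]1CCBr | intermediate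
15 | 12-bromo-13,14,15,16-tetranorlabd-8-en-3-one (5α-H, 10β-CH3) | CC1=C(CCBr)[C@@]2(C)CCC(=O)C(C)(C)[C@@H]2CC1 | intermediate
16 | 12-bromo-13,14,15,16-tetranorlabd-8-en-3β-ol | CC1=C(CCBr)[C@@]2(C)CC[C@H](O)C(C)(C)[C@@H]2CC1 | intermediate
17 | 12-bromo-3β-(triethylsilyloxy)-13,14,15,16-tetranorlabd-8-ene | CC1=C(CCBr)[C@@]2(C)CC[C@H](O[Si](CC)(CC)CC)C(C)(C)[C@@H]2CC1 | intermediate
18 | methyl but-2-ynoate | CC#CC(=O)OC | starting material
19 | Grignard reagent of 17 (C12–MgBr) | CC1=C(CC[Mg]Br)[C@@]2(C)CC[C@H](O[Si](CC)(CC)CC)C(C)(C)[C@@H]2CC1 | intermediate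
20 | alkylcopper of 17 (C12–Cu) | CC1=C(CC[Cu])[C@@]2(C)CC[C@H](O[Si](CC)(CC)CC)C(C)(C)[C@@H]2CC1 | intermediate
21 | methyl 3β-(triethylsilyloxy)labda-8,13E-dien-15-oate | CC1=C(CC/C(C)=C/C(=O)OC)[C@@]2(C)CC[C@H](O[Si](CC)(CC)CC)C(C)(C)[C@@H]2CC1 | intermediate
22 | methyl 7-oxo-3β-(triethylsilyloxy)labda-8,13E-dien-15-oate | CC1=C(CC/C(C)=C/C(=O)OC)[C@@]2(C)CC[C@H](O[Si](CC)(CC)CC)C(C)(C)[C@@H]2CC1=O | intermediate
23 | methyl 8α,9α-epoxy-7-oxo-3β-(triethylsilyloxy)labd-13E-en-15-oate | C[C@]12O[C@@]1(CC/C(C)=C/C(=O)OC)[C@@]3(C)CC[C@H](O[Si](CC)(CC)CC)C(C)(C)[C@@H]3CC2=O | intermediate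
24 | methyl 9α-hydroxy-3β-(triethylsilyloxy)labda-7,13E-dien-15-oate | CC1=CC[C@H]2C(C)(C)[C@@H](O[Si](CC)(CC)CC)CC[C@]2(C)[C@]1(CC/C(C)=C/C(=O)OC)O | intermediate
25 | benzoyl chloride | O=C(Cl)c1ccccc1 | starting material
26 | potassium 9α-alkoxide of 24 | CC1=CC[C@H]2C(C)(C)[C@@H](O[Si](CC)(CC)CC)CC[C@]2(C)[C@]1(CC/C(C)=C/C(=O)OC)[O-].[K+] | intermediate
27 | methyl 9α-benzoyloxy-3β-(triethylsilyloxy)labda-7,13E-dien-15-oate | CC1=CC[C@H]2C(C)(C)[C@@H](O[Si](CC)(CC)CC)CC[C@]2(C)[C@]1(CC/C(C)=C/C(=O)OC)OC(=O)c1ccccc1 | intermediate
28 | 9α-benzoyloxy-3β-(triethylsilyloxy)labda-7,13E-dien-15-oic acid | CC1=CC[C@H]2C(C)(C)[C@@H](O[Si](CC)(CC)CC)CC[C@]2(C)[C@]1(CC/C(C)=C/C(=O)O)OC(=O)c1ccccc1 | intermediate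
29 | 9α-benzoyloxy-3β-hydroxylabda-7,13E-dien-15-oic acid | CC1=CC[C@H]2C(C)(C)[C@@H](O)CC[C@]2(C)[C@]1(CC/C(C)=C/C(=O)O)OC(=O)c1ccccc1 | target

Total step count: 17. Longest linear sequence: 17 steps (from 1).

**Steps most likely to fail**

**Step 8 (new method).**
- What may go wrong: proton loss from the ring-enlarged cation may outrun the closure of ring B. The loss could occur at C1, at CH3-20 or, with erosion of optical purity, at C5. An epimeric cyclopropane may also open with inversion toward a cis-fused product.
- Fallback: the two events are separated, each in a known form.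
- Setting out from 12, warm dilute H2SO4 in aqueous dioxane should add water at the tertiary cyclopropane carbon, as in the hydration of thujane-type bicyclo[3.1.0]hexanes. This gives the ring-enlarged (3S)-3-[(3E)-6-bromo-3-methylhex-3-en-1-yl]-4-hydroxy-2,2,4-trimethylcyclohexan-1-one F1. In it ring A is already six-membered and both cyclopropane centres are gone.
- This hydroxy ketone is then a classical tertiary-alcohol initiator of a cation–olefin cyclisation (SnCl4, CH2Cl2, −78 °C). Brief treatment of the crude alkene mixture with p-TsOH in warm benzene brings the double bond to C8=C9. The sequence comes back to the route at 15.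

**Step 5.**
- What may go wrong: soft enolisation of the hindered, α-branched ester by the bulky bromoborane may be too slow, or the facial discrimination may be poor.
- Fallback: setting out from 7, a standard Ireland–Claisen rearrangement (LiN(i-Pr)2, Me3SiCl, THF, −78 → 23 °C; dilute acid) gives racemic 3-[(3E)-6-bromo-3-methylhex-3-en-1-yl]-2,2,4-trimethylpent-4-enoic acid F2.
- This acid is resolved by crystallisation of the 1-phenylethylammonium salt of the (3R)-acid F3, with the amine enantiomer chosen to make this the less soluble salt. Acidification of the salt comes back to the route at 9.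

**Step 15.**
- What may go wrong: the axial 9α-alkoxide, wedged between C10 and C8, may acylate too slowly, so that γ-deprotonation of the enoate or elimination takes over.
- Fallback: the C9–O bond is made with the benzoate already attached, and steps 12–15 are bypassed.
- Setting out from 21, a Kharasch–Sosnovsky allylic benzoyloxylation is used (CuBr cat., tert-butyl perbenzoate, benzene, 80 °C). The tert-butoxyl radical abstracts the accessible ring hydrogen at C7. The C7–C8–C9 allyl radical is taken up by divalent copper benzoate as a trivalent allylcopper species bound at the less hindered C7 on the α-face. Its pericyclic collapse delivers benzoate to the distal, more substituted terminus C9 on the same face.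
- This comes back to the route at 27. No new compound is made on this way (F0).

Further compounds
F1 | step 8 | (3S)-3-[(3E)-6-bromo-3-methylhex-3-en-1-yl]-4-hydroxy-2,2,4-trimethylcyclohexan-1-one (either C4 epimer) | O=C1CCC(C)(O)[C@@H](CC/C(C)=C/CCBr)C1(C)C
F2 | step 5 | racemic 3-[(3E)-6-bromo-3-methylhex-3-en-1-yl]-2,2,4-trimethylpent-4-enoic acid | OC(=O)C(C)(C)C(CC/C(C)=C/CCBr)C(C)=C
F3 | step 5 | 1-phenylethylammonium salt of the (3R)-acid (one amine enantiomer, drawn without its configuration) | [O-]C(=O)C(C)(C)[C@H](CC/C(C)=C/CCBr)C(C)=C.CC([NH3+])c1ccccc1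
F0 | step 15 | none | none
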